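**Plan**
1. Retrosynthesis: the epoxide goes back to the C12=C13 alkene, and the lactone is cut at C3–C18 (vinyl-radical closure from the C2 oxygen). Ring A is then cut at C4–C9 and C1–C2 (and C2–C3, with C2 coming from carbon monoxide), which also opens ring B; earlier cuts are C8–C9 (sp3–sp2 coupling), C12=C13 (metathesis) and C5–C6 ([3,3] shift of an achiral allyl ester).
2. Forward: ring C first (ester-enolate Claisen, then ring-closing metathesis), the two side arms next, rings B and A together in one cyclocarbonylation, then the lactone ring, and the epoxide last (15 steps).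
3. Enabling feature: ring A holds the quaternary C9 (bearing C17H2OAc) next to C1H2 and the oxygen-bearing C2. C1=C9 can therefore be a 2-substituted allyl acetate, C3≡C4 a terminal alkyne on C5, and C2 free CO; the two arms sit trans on the cycloheptene ring C, so ring B can close as a chair.
4. Stereochemistry: C5 and C6 come from one reagent-controlled Claisen rearrangement. C9 is relayed in the cyclocarbonylation, C2 by hydride attack anti to C17, C3 by the oxygen tether, C4 by hydrogen transfer anti to C17, and C12/C13 by attack anti to the C16 methyl.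

Key step: step 10

Numbering used for the polycycles (cyathane type): ring A = C1, C2, C3, C4, C9; ring B = C4 to C9; ring C = C5, C6, C14, C13, C12, C11, C10. C15 = CH3 on C12, C16 = CH3 on C6, C17 = CH2O on C9; C18 (on C3), C19 (=CH2) and C20 (C=O) are the lactone carbons. β is the face of C16, α the face of C17.

Assumption: the (S,S) controller is written in step 4 by analogy with simple allyl esters; its sense of induction is not derived here, and the (R,R) controller would be used, with no other change, if it is the one that leads to 10.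

**Step 1**
Reactants: 1 pent-1-en-4-yne
Product: 4 (2E)-3-methylhexa-2,5-dien-1-ol, via alkenylalane 2 (not isolated), via lithium alkenylaluminate 3 (not isolated)
Conditions: AlMe3, Cp2ZrCl2 (cat.), CH2Cl2, 0 °C to rt; then n-BuLi, THF, −78 °C; (CH2O)n, rt; aq. HCl
Reagents that add atoms: trimethylaluminium C[Al](C)C; formaldehyde (from paraformaldehyde) C=O
Why: Zirconium-catalysed Negishi carboalumination should add CH3 and Al syn across the terminal alkyne (Al on the terminal carbon), and hydroxymethylation of the derived alanate with retention fixes the E geometry.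

**Step 2**
Reactants: 5 5-oxohexanoic acid
Product: 6 5-methylhex-5-enoic acid
Conditions: Ph3PCH3Br, KOtBu (excess), THF, 0 °C to rt; aq. HCl
Reagents that add atoms: methyltriphenylphosphonium bromide C[P+](c1ccccc1)(c1ccccc1)c1ccccc1.[Br-]
Why: Wittig methylenation of the ketone, in which the carboxylate formed by the extra base is inert to the ylide.

**Step 3**
Reactants: 4 (2E)-3-methylhexa-2,5-dien-1-ol; 6 5-methylhex-5-enoic acid
Product: 7 (2E)-3-methylhexa-2,5-dien-1-yl 5-methylhex-5-enoate
Conditions: DCC, DMAP (cat.), CH2Cl2, 0 °C to rt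
Reagents that add atoms: none
Why: Steglich esterification of a primary allylic alcohol under neutral conditions that should leave the skipped diene untouched.

**Step 4**
Reactants: 7 (2E)-3-methylhexa-2,5-dien-1-yl 5-methylhex-5-enoate
Product: 10 (2S,3R)-3-ethenyl-3-methyl-2-(3-methylbut-3-en-1-yl)hex-5-enoic acid, via boron ketene acetal 8 (not isolated), via acyloxyborane 9 (not isolated)
Conditions: (S,S)-bis-sulfonamide controller, BBr3, CH2Cl2 (forms the bromodiazaborolidine); then 7, i-Pr2NEt, CH2Cl2, −78 °C; −20 to 4 °C; aq. work-up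
Reagents that add atoms: none
Why: Enantioselective Ireland–Claisen rearrangement of a chiral boron ketene acetal: the Z O-boron enolate expected with i-Pr2NEt in CH2Cl2 and the E alkene should react through a chair transition state, which sets the relative configuration at C5/C6, while the C2-symmetric diazaborolidine selects the enolate face.

**Step 5**
Reactants: 10 (2S,3R)-3-ethenyl-3-methyl-2-(3-methylbut-3-en-1-yl)hex-5-enoic acid
Product: 11 methyl (2S,3R)-3-ethenyl-3-methyl-2-(3-methylbut-3-en-1-yl)hex-5-enoate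
Conditions: TMSCHN2, MeOH/PhMe, 0 °C
Reagents that add atoms: (trimethylsilyl)diazomethane C[Si](C)(C)C=[N+]=[N-]
Why: O-methylation of the carboxylic acid through the methyldiazonium ion needs no base, so C5 cannot epimerise.

**Step 6**
Reactants: 11 methyl (2S,3R)-3-ethenyl-3-methyl-2-(3-methylbut-3-en-1-yl)hex-5-enoate
Product: 12 methyl (1S,2R)-2-ethenyl-2,5-dimethylcyclohept-4-ene-1-carboxylate
Conditions: second-generation Grubbs catalyst (5 mol %), CH2Cl2 (5 mM), 40 °C
Reagents that add atoms: none
Why: Ring-closing metathesis: the catalyst should load at the unhindered allyl group and close onto the isopropenyl group to give the trisubstituted cycloheptene, whereas the vinyl group on the quaternary C6 loads slowly and could only close a four-membered ring from the allyl-bound carbene.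

**Step 7**
Reactants: 12 methyl (1S,2R)-2-ethenyl-2,5-dimethylcyclohept-4-ene-1-carboxylate; 13 2-bromoprop-2-en-1-ol
Product: 15 methyl (1S,2S)-2-[3-(hydroxymethyl)but-3-en-1-yl]-2,5-dimethylcyclohept-4-ene-1-carboxylate, via B-alkyl-9-BBN 14 (not isolated)
Conditions: 9-BBN, THF, 0 °C to rt; then 13, Pd(dppf)Cl2 (5 mol %), AsPh3, aq. K3PO4, DMF, rt to 50 °C
Reagents that add atoms: none
Why: Anti-Markovnikov hydroboration with 9-BBN should take the monosubstituted vinyl group over the trisubstituted ring alkene, and the B-alkyl Suzuki–Miyaura coupling with the vinyl bromide joins C8 to C9 without touching a stereocentre.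

**Step 8**
Reactants: 15 methyl (1S,2S)-2-[3-(hydroxymethyl)but-3-en-1-yl]-2,5-dimethylcyclohept-4-ene-1-carboxylate
Product: 17 4-[(1S,7S)-7-ethynyl-1,4-dimethylcyclohept-3-en-1-yl]-2-methylidenebutan-1-ol, via aldehyde 16 (not isolated)
Conditions: DIBAL-H (2.3 equiv), CH2Cl2, −78 °C; then MeOH, dimethyl (1-diazo-2-oxopropyl)phosphonate, K2CO3, −78 °C to rt
Reagents that add atoms: dimethyl (1-diazo-2-oxopropyl)phosphonate CC(=O)C(=[N+]=[N-])P(=O)(OC)OC
Why: Partial reduction of the hindered ester (aluminium hemiacetal stable at −78 °C) followed in the same flask by Ohira–Bestmann homologation (Seyferth–Gilbert type) should give the terminal alkyne, and the mild base should leave C5, which lies next to the quaternary C6, unchanged.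

**Step 9**
Reactants: 17 4-[(1S,7S)-7-ethynyl-1,4-dimethylcyclohept-3-en-1-yl]-2-methylidenebutan-1-ol
Product: 18 4-[(1S,7S)-7-ethynyl-1,4-dimethylcyclohept-3-en-1-yl]-2-methylidenebutyl acetate
Conditions: Ac2O, pyridine, DMAP (cat.), CH2Cl2, 0 °C to rt
Reagents that add atoms: acetic anhydride CC(=O)OC(C)=O
Why: DMAP-catalysed acylation of the primary allylic alcohol installs the C17 acetate of the target before the metal-mediated step.

**Step 10**
Reactants: 18 4-[(1S,7S)-7-ethynyl-1,4-dimethylcyclohept-3-en-1-yl]-2-methylidenebutyl acetate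
Product: 20 (5S,6S,9R)-2-oxo-18,19,20-trinorcyatha-3,12-dien-17-yl acetate, via alkyne–Co2(CO)6 complex 19 (not isolated)
Conditions: Co2(CO)8 (1.1 equiv), CH2Cl2, rt; then NMO (8 equiv), 0 °C to rt
Reagents that add atoms: dicobalt octacarbonyl O=C=[Co](=C=O)(=C=O)(=C=O)[Co](=C=O)(=C=O)(=C=O)=C=O
Why: Intramolecular Pauson–Khand reaction: complex 19 loses CO on N-oxide treatment, the tethered 1,1-disubstituted alkene inserts into the Co–C4 bond (C4–C9), CO inserts at C1 (C1–C2) and reductive elimination closes C2–C3. The closest known type is the N-oxide-promoted cyclocarbonylation of 1,7-enynes that carry a 1,1-disubstituted alkene and are held on a ring. Ring B closes in the 6-exo sense at the alkene carbon joined to the tether, and ring A is the cyclopentenone assembled from C3, C4, C9, C1 and CO. The only new stereocentre, C9, should be set by a chair-like insertion transition state in which the ring C bonds at C5 and C6 are both equatorial, so that C1 lies in the plane of the forming enone and C17 is axial on the face opposite the axial C16 methyl. The step needs the side-chain alkene to react rather than C12=C13, which the substrate secures because the ring alkene could only give a strained bridged metallacycle; the regiochemistry is fixed by the tether.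

**Step 11**
Reactants: 20 (5S,6S,9R)-2-oxo-18,19,20-trinorcyatha-3,12-dien-17-yl acetate
Product: 21 (2S,5S,6S,9R)-2-hydroxy-18,19,20-trinorcyatha-3,12-dien-17-yl acetate
Conditions: NaBH4, CeCl3·7H2O, MeOH, −78 °C
Reagents that add atoms: none
Why: Luche 1,2-reduction in which hydride should add to C2 from the β face, opposite the axial C17 arm on C9, to give the 2α allylic alcohol while the acetate survives at low temperature.

**Step 12**
Reactants: 21 (2S,5S,6S,9R)-2-hydroxy-18,19,20-trinorcyatha-3,12-dien-17-yl acetate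
Product: 22 (2S,5S,6S,9R)-2-[(2-bromo-1-methoxyprop-2-en-1-yl)oxy]-18,19,20-trinorcyatha-3,12-dien-17-yl acetate (acetal epimers)
Conditions: methoxyallene, NBS, CH2Cl2, −78 to −20 °C
Reagents that add atoms: methoxyallene COC=C=C; N-bromosuccinimide O=C1CCC(=O)N1Br
Why: Bromoalkoxylation (cohalogenation) of the allenyl ether: bromine should add to the central allene carbon and the C2 alcohol trap the oxocarbenium ion, the enol ether being far more nucleophilic than the two trisubstituted alkenes, with C2 unchanged.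

**Step 13**
Reactants: 22 (2S,5S,6S,9R)-2-[(2-bromo-1-methoxyprop-2-en-1-yl)oxy]-18,19,20-trinorcyatha-3,12-dien-17-yl acetate (acetal epimers)
Product: 23 (2S,3S,4S,5R,6S,9R)-20-methoxy-2,20-epoxycyatha-12,18(19)-dien-17-yl acetate (C20 epimers)
Conditions: Bu3SnH (slow addition), AIBN (cat.), PhH, 80 °C
Reagents that add atoms: none
Why: Ueno–Stork-type radical cyclization: the C18 vinyl radical should close 5-exo onto C3 on the α face imposed by the O–C2 tether (cis ring fusion), and the tertiary C4 radical should take hydrogen from the stannane axially on the β face, anti to C17 and to the new ring, giving the trans junction of rings A and B.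

**Step 14**
Reactants: 23 (2S,3S,4S,5R,6S,9R)-20-methoxy-2,20-epoxycyatha-12,18(19)-dien-17-yl acetate (C20 epimers)
Product: 25 (2S,3S,4S,5R,6S,9R)-20-oxo-2,20-epoxycyatha-12,18(19)-dien-17-yl acetate, via lactol 24 (not isolated)
Conditions: CrO3, H2SO4, H2O/acetone, 0 °C
Reagents that add atoms: water O
Why: Jones oxidation, in which acid hydrolysis of the methyl acetal to the lactol and chromic acid oxidation should give the α-methylene γ-lactone from both acetal epimers without touching a stereocentre.

**Step 15**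
Reactants: 25 (2S,3S,4S,5R,6S,9R)-20-oxo-2,20-epoxycyatha-12,18(19)-dien-17-yl acetate
Product: 26 (2S,3S,4S,5R,6S,9R,12S,13R)-20-oxo-2,20:12,13-diepoxycyath-18(19)-en-17-yl acetate
Conditions: mCPBA, CH2Cl2, 0 °C
Reagents that add atoms: 3-chloroperbenzoic acid OOC(=O)c1cccc(Cl)c1
Why: Prilezhaev epoxidation: the electron-rich trisubstituted C12=C13 alkene should react while the conjugated exocyclic alkene of the lactone does not, and the peracid should attack the α face, anti to the axial C16 methyl on the homoallylic C6.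

**Compound list**
1 | pent-1-en-4-yne | C=CCC#C | starting material
2 | (E)-dimethyl(2-methylpenta-1,4-dien-1-yl)alane | C=CC/C(C)=C/[Al](C)C | intermediate
3 | lithium butyl(dimethyl)[(E)-2-methylpenta-1,4-dien-1-yl]aluminate | [Li+].C=CC/C(C)=C/[Al-](C)(C)CCCC | intermediate
4 | (2E)-3-methylhexa-2,5-dien-1-ol | C=CC/C(C)=C/CO | intermediate
5 | 5-oxohexanoic acid | CC(=O)CCCC(=O)O | starting material
6 | 5-methylhex-5-enoic acid | C=C(C)CCCC(=O)O | intermediate
7 | (2E)-3-methylhexa-2,5-dien-1-yl 5-methylhex-5-enoate | C=CC/C(C)=C/COC(=O)CCCC(C)=C | intermediate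
8 | Z O-boron ketene acetal of 7 (alkyl chain cis to O–B; boron in a (4S,5S)-1,3-bis{[3,5-bis(trifluoromethyl)phenyl]sulfonyl}-4,5-diphenyl-1,3,2-diazaborolidine) | C=C(C)CC/C=C(\OB1N(S(=O)(=O)c2cc(cc(c2)C(F)(F)F)C(F)(F)F)[C@@H](c2ccccc2)[C@H](c2ccccc2)N1S(=O)(=O)c1cc(cc(c1)C(F)(F)F)C(F)(F)F)OC/C=C(\C)CC=C | intermediate
9 | acyloxyborane of 10 (same diazaborolidinyl group on the carboxyl oxygen) | C=C[C@@](C)(CC=C)[C@H](CCC(C)=C)C(=O)OB1N(S(=O)(=O)c2cc(cc(c2)C(F)(F)F)C(F)(F)F)[C@@H](c2ccccc2)[C@H](c2ccccc2)N1S(=O)(=O)c1cc(cc(c1)C(F)(F)F)C(F)(F)F | intermediate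
10 | (2S,3R)-3-ethenyl-3-methyl-2-(3-methylbut-3-en-1-yl)hex-5-enoic acid | C=C[C@@](C)(CC=C)[C@H](CCC(C)=C)C(=O)O | intermediate
11 | methyl (2S,3R)-3-ethenyl-3-methyl-2-(3-methylbut-3-en-1-yl)hex-5-enoate | C=C[C@@](C)(CC=C)[C@H](CCC(C)=C)C(=O)OC | intermediate
12 | methyl (1S,2R)-2-ethenyl-2,5-dimethylcyclohept-4-ene-1-carboxylate | COC(=O)[C@H]1CCC(C)=CC[C@]1(C)C=C | intermediate
13 | 2-bromoprop-2-en-1-ol | C=C(Br)CO | starting material
14 | methyl (1S,2S)-2-[2-(9-borabicyclo[3.3.1]nonan-9-yl)ethyl]-2,5-dimethylcyclohept-4-ene-1-carboxylate | COC(=O)[C@H]1CCC(C)=CC[C@]1(C)CCB1C2CCCC1CCC2 | intermediate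
15 | methyl (1S,2S)-2-[3-(hydroxymethyl)but-3-en-1-yl]-2,5-dimethylcyclohept-4-ene-1-carboxylate | COC(=O)[C@H]1CCC(C)=CC[C@]1(C)CCC(=C)CO | intermediate
16 | (1S,2S)-2-[3-(hydroxymethyl)but-3-en-1-yl]-2,5-dimethylcyclohept-4-ene-1-carbaldehyde | O=C[C@H]1CCC(C)=CC[C@]1(C)CCC(=C)CO | intermediate
17 | 4-[(1S,7S)-7-ethynyl-1,4-dimethylcyclohept-3-en-1-yl]-2-methylidenebutan-1-ol | C#C[C@H]1CCC(C)=CC[C@]1(C)CCC(=C)CO | intermediate
18 | 4-[(1S,7S)-7-ethynyl-1,4-dimethylcyclohept-3-en-1-yl]-2-methylidenebutyl acetate | C#C[C@H]1CCC(C)=CC[C@]1(C)CCC(=C)COC(C)=O | intermediate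
19 | hexacarbonyldicobalt complex of the alkyne of 18 (C3 and C4 each bound to both cobalt atoms) | O=C=[Co]12(=C=O)(=C=O)[Co]3(=C=O)(=C=O)(=C=O)[CH]1C23[C@H]1CCC(C)=CC[C@]1(C)CCC(=C)COC(C)=O | intermediate
20 | (5S,6S,9R)-2-oxo-18,19,20-trinorcyatha-3,12-dien-17-yl acetate (tricyclic enone; 9α-CH2OAc, 6β-CH3, 5α-H) | O=C2C[C@]3(COC(C)=O)CC[C@@]4(C)CC=C(C)CC[C@@H]4C3=C2 | intermediate
21 | (2S,5S,6S,9R)-2-hydroxy-18,19,20-trinorcyatha-3,12-dien-17-yl acetate (2α-OH) | O[C@H]2C[C@]3(COC(C)=O)CC[C@@]4(C)CC=C(C)CC[C@@H]4C3=C2 | intermediate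
22 | (2S,5S,6S,9R)-2-[(2-bromo-1-methoxyprop-2-en-1-yl)oxy]-18,19,20-trinorcyatha-3,12-dien-17-yl acetate (both acetal epimers) | C=C(Br)C(OC)O[C@H]2C[C@]3(COC(C)=O)CC[C@@]4(C)CC=C(C)CC[C@@H]4C3=C2 | intermediate
23 | (2S,3S,4S,5R,6S,9R)-20-methoxy-2,20-epoxycyatha-12,18(19)-dien-17-yl acetate (both C20 epimers; 3β-H, 4β-H) | C=C1C(OC)O[C@H]2C[C@]3(COC(C)=O)CC[C@@]4(C)CC=C(C)CC[C@@H]4[C@H]3[C@@H]12 | intermediate
24 | (2S,3S,4S,5R,6S,9R)-20-hydroxy-2,20-epoxycyatha-12,18(19)-dien-17-yl acetate (lactol) | C=C1C(O)O[C@H]2C[C@]3(COC(C)=O)CC[C@@]4(C)CC=C(C)CC[C@@H]4[C@H]3[C@@H]12 | intermediate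
25 | (2S,3S,4S,5R,6S,9R)-20-oxo-2,20-epoxycyatha-12,18(19)-dien-17-yl acetate (α-methylene lactone) | C=C1C(=O)O[C@H]2C[C@]3(COC(C)=O)CC[C@@]4(C)CC=C(C)CC[C@@H]4[C@H]3[C@@H]12 | intermediate
26 | (2S,3S,4S,5R,6S,9R,12S,13R)-20-oxo-2,20:12,13-diepoxycyath-18(19)-en-17-yl acetate (12α,13α-epoxide) | C=C1C(=O)O[C@H]2C[C@]3(COC(C)=O)CC[C@@]4(C)C[C@H]5O[C@@]5(C)CC[C@@H]4[C@H]3[C@@H]12 | target

**Step count and risks**
Total step count: 15. Longest linear sequence: 14 steps (steps 1 and 3 to 15).

Most likely to fail: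

1. Step 10. The hindered 1,1-disubstituted alkene of a 1,7-enyne may insert too slowly, so that the alkyne is lost from cobalt (decomplexation or reduction) before ring B closes. Fallback, setting out from 17 and coming back at 20: the alkynol is silylated at carbon and oxygen (n-BuLi, 2.2 equiv, then TMSCl, THF, −78 °C) to the C,O-bis(trimethylsilyl) derivative F1. Zirconocene-mediated enyne bicyclization (Cp2ZrCl2, n-BuLi 2 equiv, THF, −78 °C to rt) should give the zirconabicycle F2 with the same chair preference at C9. Carbonylation (CO, 1 atm, 0 °C) and aqueous HCl work-up should give the 3-trimethylsilyl enone alcohol F3; protodesilylation (MeSO3H, CH2Cl2, 0 °C) gives the enone alcohol F4, which is acetylated (Ac2O, pyridine) to 20.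

2. Step 4. The [3,3] shift of the boron ketene acetal may be slow at low temperature, and control of enolate geometry or face may be incomplete, which would give low conversion or a mixture of stereoisomers. Fallback, setting out from 7 and coming back at 10: the rearrangement is run without a chiral controller (LDA, THF–HMPA, −78 °C, then TMSCl, then rt), through the Z trimethylsilyl ketene acetal F5 and the racemic silyl ester F6, to the racemic acid F7 of the same relative configuration. The acid is resolved by crystallization of the 1-phenylethylammonium salt F8 (amine enantiomer as required for the salt of 10 to be the less soluble), and aqueous HCl returns 10.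

3. Step 13. Hydrogen transfer to the vinyl radical before the 5-exo closure, and later migration or hydration of the exocyclic alkene of the allylic acetal, may erode the route to the methylene lactone. Fallback, setting out from 21 and coming back at 25: bromoacetalization with ethyl vinyl ether and NBS (CH2Cl2, −40 °C) gives the ethyl bromoacetal F9. The alkyl radical closure (Bu3SnH, AIBN, PhH, 80 °C) gives the cyclic ethyl acetal F10 with the same cis fusion and β hydrogen at C4. Jones oxidation, through the lactol F11, gives the saturated lactone F12. Kinetic enolization of the lactone, the more acidic ester (LDA, THF, −78 °C), and dimethyl(methylidene)ammonium iodide give the Mannich base F13, which is quaternised (MeI) to the ammonium iodide F14 and eliminated (NaHCO3) to 25.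

**Further compounds**
F1 | step 10 | C,O-bis(trimethylsilyl) derivative of 17 (silyl alkyne and silyl ether) | C[Si](C)(C)C#C[C@H]1CCC(C)=CC[C@]1(C)CCC(=C)CO[Si](C)(C)C
F2 | step 10 | zirconabicycle (Cp2Zr bound to C3 and C1; C4–C9 bond formed) | C[Si](C)(C)C1=C2[C@H]3CCC(C)=CC[C@]3(C)CC[C@@]2(CO[Si](C)(C)C)C[Zr]1(C1C=CC=C1)C1C=CC=C1
F3 | step 10 | 3-(trimethylsilyl) enone alcohol (17-hydroxy, 3-silyl analogue of 20) | O=C2C[C@]3(CO)CC[C@@]4(C)CC=C(C)CC[C@@H]4C3=C2[Si](C)(C)C
F4 | step 10 | enone alcohol (17-hydroxy analogue of 20) | O=C2C[C@]3(CO)CC[C@@]4(C)CC=C(C)CC[C@@H]4C3=C2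
F5 | step 4 | Z trimethylsilyl ketene acetal of 7 | C=C(C)CC/C=C(\O[Si](C)(C)C)OC/C=C(\C)CC=C
F6 | step 4 | racemic trimethylsilyl ester (10 and its antipode as silyl esters) | C=C[C@@](C)(CC=C)[C@H](CCC(C)=C)C(=O)O[Si](C)(C)C.C=C[C@](C)(CC=C)[C@@H](CCC(C)=C)C(=O)O[Si](C)(C)C
F7 | step 4 | racemic acid (10 and its antipode) | C=C[C@@](C)(CC=C)[C@H](CCC(C)=C)C(=O)O.C=C[C@](C)(CC=C)[C@@H](CCC(C)=C)C(=O)O
F8 | step 4 | 1-phenylethylammonium salt of 10 (the structure does not show the hand of the amine) | C=C[C@@](C)(CC=C)[C@H](CCC(C)=C)C(=O)[O-].CC([NH3+])c1ccccc1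
F9 | step 13 | 2-O-(2-bromo-1-ethoxyethyl) ether of 21 (acetal epimers) | BrCC(OCC)O[C@H]2C[C@]3(COC(C)=O)CC[C@@]4(C)CC=C(C)CC[C@@H]4C3=C2
F10 | step 13 | cyclic ethyl acetal (C18 = CH2; 20-ethoxy-2,20-epoxycyath-12-en-17-yl acetate) | C1C(OCC)O[C@H]2C[C@]3(COC(C)=O)CC[C@@]4(C)CC=C(C)CC[C@@H]4[C@H]3[C@@H]12
F11 | step 13 | lactol (20-hydroxy analogue of F10) | C1C(O)O[C@H]2C[C@]3(COC(C)=O)CC[C@@]4(C)CC=C(C)CC[C@@H]4[C@H]3[C@@H]12
F12 | step 13 | saturated γ-lactone (19-nor analogue of 25) | C1C(=O)O[C@H]2C[C@]3(COC(C)=O)CC[C@@]4(C)CC=C(C)CC[C@@H]4[C@H]3[C@@H]12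
F13 | step 13 | α-(dimethylaminomethyl) lactone (C18 epimers) | CN(C)CC1C(=O)O[C@H]2C[C@]3(COC(C)=O)CC[C@@]4(C)CC=C(C)CC[C@@H]4[C@H]3[C@@H]12
F14 | step 13 | trimethylammonium iodide of F13 | C[N+](C)(C)CC1C(=O)O[C@H]2C[C@]3(COC(C)=O)CC[C@@]4(C)CC=C(C)CC[C@@H]4[C@H]3[C@@H]12.[I-]
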